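The route rests on reading C4 of the middle flavan-3-ol unit as an aldehyde carbon: in the target it is a methine bonded to two phloroglucinol-type ring carbons, C4a of its own A ring and C8 of the lower epiafzelechin. The precursor is therefore an acyclic aryl ether, the middle A ring (already carrying the upper flavan at C8) O-linked to a threo 3-aryl-2-benzyloxypropanal diethyl acetal. One Lewis-acid operation ionises the acetal, closes the pyran C ring by Friedel–Crafts attack of C4a on C4, re-ionises the resulting 4-ethoxyflavan and lets the lower unit capture the C4 cation as in proanthocyanidin biosynthesis, setting C4 from C3.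

Key step: step 11

Remark: (−)-epiafzelechin (15) is taken as a purchasable natural flavan-3-ol. The catalyst antipodes named in steps 3 and 5 are assigned by analogy with simpler cis-alkenes and cyclic enones and would be exchanged if the facial sense proved opposite.

Step 1
Reactants: 1 1-(benzyloxy)-4-iodobenzene; 2 3,3-diethoxyprop-1-yne
Product: 3 1-(benzyloxy)-4-(3,3-diethoxyprop-1-yn-1-yl)benzene
Conditions: PdCl2(PPh3)2 (2 mol%), CuI (4 mol%), Et3N, THF, rt
Reagents that add atoms: none
Why: Sonogashira coupling of an aryl iodide with a terminal alkyne, under amine base that leaves the acetal untouched.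

Step 2
Reactants: 3 1-(benzyloxy)-4-(3,3-diethoxyprop-1-yn-1-yl)benzene
Product: 4 (Z)-1-(benzyloxy)-4-(3,3-diethoxyprop-1-en-1-yl)benzene
Conditions: H2 (1 atm), Lindlar catalyst, quinoline, EtOAc, rt
Reagents that add atoms: none
Why: Lindlar semihydrogenation adds H2 syn to the alkyne and should stop at the Z-alkene, the poisoned catalyst sparing the aryl benzyl ether.

Step 3
Reactants: 4 (Z)-1-(benzyloxy)-4-(3,3-diethoxyprop-1-en-1-yl)benzene
Product: 5 (2S,3S)-2-[4-(benzyloxy)phenyl]-3-(diethoxymethyl)oxirane (cis-epoxide)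
Conditions: (S,S)-(salen)Mn(III)Cl Jacobsen catalyst (5 mol%), 4-phenylpyridine N-oxide (20 mol%), aq. NaOCl (pH 11.3), CH2Cl2, 0 °C
Reagents that add atoms: sodium hypochlorite, [Na+].[O-]Cl
Why: Jacobsen–Katsuki epoxidation of a cis-disubstituted aryl alkene, in which the chiral Mn-oxo species selects the enantioface and sets both epoxide centres at once while the basic medium preserves the acetal.

Step 4
Reactants: 6 7-hydroxy-4H-chromen-4-one
Product: 7 7-(benzyloxy)-4H-chromen-4-one
Conditions: BnBr, K2CO3, acetone, reflux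
Reagents that add atoms: benzyl bromide, BrCc1ccccc1
Why: Williamson etherification of the only acidic hydroxyl.

Step 5
Reactants: 7 7-(benzyloxy)-4H-chromen-4-one; 8 [4-(benzyloxy)phenyl]boronic acid
Product: 9 (2S)-7-(benzyloxy)-2-[4-(benzyloxy)phenyl]chroman-4-one
Conditions: Pd(TFA)2 (5 mol%), (R)-t-BuPyOx (6 mol%), NH4PF6 (30 mol%), H2O (5 equiv), ClCH2CH2Cl, 60 °C
Reagents that add atoms: none
Why: Pd-catalysed asymmetric conjugate addition of an arylboronic acid to a chromone, in which the chiral pyridine-oxazoline aryl-Pd species selects the enantioface of C2=C3 in the carbopalladation and water protonates the Pd enolate, setting C2 of the upper unit.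

Step 6
Reactants: 9 (2S)-7-(benzyloxy)-2-[4-(benzyloxy)phenyl]chroman-4-one
Product: 10 (2S,4S)-7-(benzyloxy)-2-[4-(benzyloxy)phenyl]chroman-4-ol (2,4-cis)
Conditions: NaBH4, MeOH/THF, 0 °C
Reagents that add atoms: none
Why: Borohydride reduction of the flavanone should give the 2,4-cis alcohol by axial hydride delivery; the C4 configuration is lost again in step 7.

Step 7
Reactants: 10 (2S,4S)-7-(benzyloxy)-2-[4-(benzyloxy)phenyl]chroman-4-ol; 11 3,5-bis(benzyloxy)phenol (3 equiv)
Product: 12 3,5-bis(benzyloxy)-2-{(2S,4R)-7-(benzyloxy)-2-[4-(benzyloxy)phenyl]chroman-4-yl}phenol (2,4-trans)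
Conditions: BF3·OEt2 (0.2 equiv), CH2Cl2, −40 to 0 °C
Reagents that add atoms: none
Why: Friedel–Crafts alkylation in which the Lewis acid ionises the 4-ol with loss of water to the 4-flavanyl cation (stabilised by O1 and the 7-benzyloxy group), which the phenol should attack at the less hindered position ortho to its free hydroxyl and from the face anti to the C2 aryl group, giving the 2,4-trans 4-arylflavan.

Step 8
Reactants: 12 3,5-bis(benzyloxy)-2-{(2S,4R)-7-(benzyloxy)-2-[4-(benzyloxy)phenyl]chroman-4-yl}phenol; 5 (2S,3S)-2-[4-(benzyloxy)phenyl]-3-(diethoxymethyl)oxirane (1.5 equiv)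
Product: 13 (2S,3R)-3-[3,5-bis(benzyloxy)-2-{(2S,4R)-7-(benzyloxy)-2-[4-(benzyloxy)phenyl]chroman-4-yl}phenoxy]-3-[4-(benzyloxy)phenyl]-1,1-diethoxypropan-2-ol (threo)
Conditions: Cs2CO3 (0.5 equiv), DMF, 90 °C
Reagents that add atoms: none
Why: SN2 opening of the cis-epoxide by the phenoxide at the benzylic carbon (the other carbon is shielded and deactivated by the acetal), with inversion, so that the cis-epoxide gives the threo ether alcohol, that is, the 2R,3R (2,3-cis) pattern of the future flavan-3-ol.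

Step 9
Reactants: 13 the threo ether alcohol
Product: 14 (2S,3R)-2-(benzyloxy)-3-[3,5-bis(benzyloxy)-2-{(2S,4R)-7-(benzyloxy)-2-[4-(benzyloxy)phenyl]chroman-4-yl}phenoxy]-3-[4-(benzyloxy)phenyl]-1,1-diethoxypropane
Conditions: NaH, BnBr, Bu4NI (cat.), THF/DMF, 0 °C to rt
Reagents that add atoms: benzyl bromide, BrCc1ccccc1
Why: Williamson benzylation of the secondary alcohol, which masks O3 in the form removed with all other benzyl groups at the end and touches no stereocentre.

Step 10
Reactants: 15 (−)-epiafzelechin, (2R,3R)-2-(4-hydroxyphenyl)chroman-3,5,7-triol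
Product: 16 5,7,4′-tri-O-benzyl-(−)-epiafzelechin, (2R,3R)-5,7-bis(benzyloxy)-2-[4-(benzyloxy)phenyl]chroman-3-ol
Conditions: BnBr (3.3 equiv), K2CO3, DMF, 0 °C to rt
Reagents that add atoms: benzyl bromide, BrCc1ccccc1
Why: Williamson etherification that is chemoselective for the three phenols over the secondary 3-hydroxyl under carbonate base.

Step 11
Reactants: 14 the benzylated acetal; 16 5,7,4′-tri-O-benzyl-(−)-epiafzelechin (3 equiv)
Product: 18 nona-O-benzyl ether of the target (3-OH of the lower unit free), via 4β-ethoxyflavan 17 (not isolated)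
Conditions: TMSOTf (0.2 equiv), 4 Å MS, CH2Cl2, −78 to −30 °C; then Et3N
Reagents that add atoms: none
Why: TMSOTf ionises the diethyl acetal to an oxocarbenium ion at C4, which the middle A ring attacks through its only free position ortho to the ether oxygen (C4a, activated ortho and para by the two benzyloxy groups), a 6-exo-trig Friedel–Crafts closure of the pyran ring that gives 4-ethoxyflavan 17. Under the same acid 17 loses ethanol to the C4 benzylic cation, stabilised by O1 and the 5- and 7-oxygens, and C8 of 16 captures it, the Lewis-acid interflavan coupling that mirrors the flavan-3,4-diol pathway of proanthocyanidin biosynthesis. The closest known reaction types are the acid-mediated cyclisation of 3-aryloxypropanal acetals to 4-alkoxychromans and the TMSOTf-mediated C4-arylation of benzylated 4-alkoxyflavan-3-ols. C4 is the only new stereocentre: in the 2,3-cis half-chair the C2 aryl group is equatorial and the 3-benzyloxy group axial, so the nucleophile should add anti to O3 and give the 3,4-trans (4β) linkage from either C4 epimer of 17. The two bond formations converge in either order, since an acyclic adduct of 16 with the oxocarbenium ion would re-ionise and close the same C4–C4a bond. The step also needs C8 over C6 attack in 16, the usual preference of 5,7-di-O-benzyl flavan-3-ols, and suppression of self-condensation, which the upper flavan blocking C8 of the middle ring and the excess of 16 should secure.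

Step 12
Reactants: 18 nona-O-benzyl ether of the target
Product: 19 (2S)-4′,7-dihydroxyflavan-(4β→8)-epiafzelechin-(4β→8)-epiafzelechin (CNP0257624.1)
Conditions: H2 (1 atm), Pd(OH)2/C, THF/MeOH/H2O, rt
Reagents that add atoms: none
Why: Hydrogenolysis of the nine benzyl ethers (eight aryl, one secondary alkyl) under neutral conditions, which should leave the ring C2–O1 bonds, the interflavan bonds and all stereocentres untouched.

Compound list
1 | 1-(benzyloxy)-4-iodobenzene | Ic1ccc(OCc2ccccc2)cc1 | starting material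
2 | 3,3-diethoxyprop-1-yne | C#CC(OCC)OCC | starting material
3 | 1-(benzyloxy)-4-(3,3-diethoxyprop-1-yn-1-yl)benzene | CCOC(OCC)C#Cc1ccc(OCc2ccccc2)cc1 | intermediate
4 | (Z)-1-(benzyloxy)-4-(3,3-diethoxyprop-1-en-1-yl)benzene | CCOC(OCC)/C=C\c1ccc(OCc2ccccc2)cc1 | intermediate
5 | (2S,3S)-2-[4-(benzyloxy)phenyl]-3-(diethoxymethyl)oxirane (cis) | CCOC(OCC)[C@H]1O[C@H]1c1ccc(OCc2ccccc2)cc1 | intermediate
6 | 7-hydroxy-4H-chromen-4-one | O=c1ccoc2cc(O)ccc12 | starting material
7 | 7-(benzyloxy)-4H-chromen-4-one | O=c1ccoc2cc(OCc3ccccc3)ccc12 | intermediate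
8 | [4-(benzyloxy)phenyl]boronic acid | OB(O)c1ccc(OCc2ccccc2)cc1 | starting material
9 | (2S)-7-(benzyloxy)-2-[4-(benzyloxy)phenyl]chroman-4-one | O=C1C[C@@H](c2ccc(OCc3ccccc3)cc2)Oc2cc(OCc3ccccc3)ccc12 | intermediate
10 | (2S,4S)-7-(benzyloxy)-2-[4-(benzyloxy)phenyl]chroman-4-ol (2,4-cis) | O[C@H]1C[C@@H](c2ccc(OCc3ccccc3)cc2)Oc2cc(OCc3ccccc3)ccc12 | intermediate
11 | 3,5-bis(benzyloxy)phenol | Oc1cc(OCc2ccccc2)cc(OCc2ccccc2)c1 | starting material
12 | 3,5-bis(benzyloxy)-2-{(2S,4R)-7-(benzyloxy)-2-[4-(benzyloxy)phenyl]chroman-4-yl}phenol (2,4-trans) | c1ccccc1COc1ccc([C@@H]2C[C@@H](c3c(OCc4ccccc4)cc(OCc4ccccc4)cc3O)c3ccc(OCc4ccccc4)cc3O2)cc1 | intermediate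
13 | (2S,3R)-3-[3,5-bis(benzyloxy)-2-{(2S,4R)-7-(benzyloxy)-2-[4-(benzyloxy)phenyl]chroman-4-yl}phenoxy]-3-[4-(benzyloxy)phenyl]-1,1-diethoxypropan-2-ol (threo) | c1ccccc1COc1ccc([C@@H]2C[C@@H](c3c(OCc4ccccc4)cc(OCc4ccccc4)cc3O[C@H](c3ccc(OCc4ccccc4)cc3)[C@H](O)C(OCC)OCC)c3ccc(OCc4ccccc4)cc3O2)cc1 | intermediate
14 | 2-O-benzyl ether of 13, (2S,3R)-2-(benzyloxy)-3-(aryloxy)-3-[4-(benzyloxy)phenyl]-1,1-diethoxypropane | c1ccccc1COc1ccc([C@@H]2C[C@@H](c3c(OCc4ccccc4)cc(OCc4ccccc4)cc3O[C@H](c3ccc(OCc4ccccc4)cc3)[C@H](OCc3ccccc3)C(OCC)OCC)c3ccc(OCc4ccccc4)cc3O2)cc1 | intermediate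
15 | (−)-epiafzelechin, (2R,3R)-2-(4-hydroxyphenyl)chroman-3,5,7-triol | Oc1cc(O)c2c(c1)O[C@H](c1ccc(O)cc1)[C@H](O)C2 | starting material
16 | 5,7,4′-tri-O-benzyl-(−)-epiafzelechin | c1ccccc1COc1cc(OCc3ccccc3)c2c(c1)O[C@H](c1ccc(OCc3ccccc3)cc1)[C@H](O)C2 | intermediate
17 | 4β-ethoxyflavan from ring closure of 14: middle unit (2R)-2,3-cis-3,4-trans with 3-OBn and 4-OEt, upper flavan at C8 (drawn as the 4β epimer; either epimer gives the same cation) | c1ccccc1COc1ccc([C@@H]2C[C@@H](c3c(OCc4ccccc4)cc(OCc4ccccc4)c4c3O[C@H](c3ccc(OCc5ccccc5)cc3)[C@H](OCc3ccccc3)[C@H]4OCC)c3ccc(OCc4ccccc4)cc3O2)cc1 | intermediate (not isolated)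
18 | nona-O-benzyl trimer: (2S)-7,4′-di-O-benzylflavan-(4β→8)-3,5,7,4′-tetra-O-benzylepiafzelechin-(4β→8)-5,7,4′-tri-O-benzylepiafzelechin | c1ccccc1COc1ccc([C@@H]2C[C@@H](c3c(OCc4ccccc4)cc(OCc4ccccc4)c4c3O[C@H](c3ccc(OCc5ccccc5)cc3)[C@H](OCc3ccccc3)[C@H]4c3c(OCc5ccccc5)cc(OCc5ccccc5)c5c3O[C@H](c3ccc(OCc6ccccc6)cc3)[C@H](O)C5)c3ccc(OCc4ccccc4)cc3O2)cc1 | intermediate
19 | (2S)-4′,7-dihydroxyflavan-(4β→8)-epiafzelechin-(4β→8)-epiafzelechin (CNP0257624.1) | Oc1ccc([C@@H]2C[C@@H](c3c(O)cc(O)c4c3O[C@H](c3ccc(O)cc3)[C@H](O)[C@H]4c3c(O)cc(O)c4c3O[C@H](c3ccc(O)cc3)[C@H](O)C4)c3ccc(O)cc3O2)cc1 | target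

Total step count: 12. Longest linear sequence: 8 steps (steps 4, 5, 6, 7, 8, 9, 11, 12).

Steps most likely to fail

Step 11. The acyclic oxocarbenium ion may be intercepted intermolecularly before ring closure, or the C4 cation may lose H3 or attack a second molecule through the free C6 of the middle ring, so that the two bond formations do not follow in the intended order. The fallback separates the two events and changes the second to thiophilic activation. It sets out from 14. Ring closure alone under a Brønsted acid (camphorsulfonic acid cat., CH2Cl2 with a few equivalents of EtOH, 0 °C), in which ethanol returns any C4 cation to the ether, should give 17 as an isolated compound. Exchange of its 4-ethoxy group (BnSH, BF3·OEt2 cat., CH2Cl2, −40 °C) should give the storable 4β-benzylthioflavan F1. F1 and 16 with AgBF4 (1.2 equiv) in THF at 0 °C should then give the interflavan bond, and the route is rejoined at 18.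

Step 8. The ortho-flavanyl group of 12 may slow SN2 attack at the secondary benzylic epoxide carbon so far that epoxide decomposition or partial ionisation, with loss of stereospecificity, takes over. The fallback changes the order of assembly and sets out from 5. Opening with the unhindered phenol 11 (Cs2CO3, DMF, 80 °C) should give the ether alcohol F2, and benzylation (NaH, BnBr) the acetal F3. The same TMSOTf cascade with 16 should then give the protected dimer F4; both ortho positions of its precursor are equivalent, so the site of ring closure stays unambiguous. The upper unit is attached last by Friedel–Crafts alkylation of F4 with flavan-4-ol 10 (TMSOTf cat., CH2Cl2, −40 °C). This relies on C8 of the upper flavan-3-ol ring of a 4→8 dimer being its most accessible nucleophilic position, and the route is rejoined at 18.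

Step 3. Oxygen transfer to the electron-rich cis-styrene may pass through a long-lived radical intermediate, with cis-to-trans leakage and eroded enantioselectivity. The fallback moves stereocontrol from the catalyst to an enantiopure partner and sets out from 4. Buffered peracid epoxidation (m-CPBA, NaHCO3, CH2Cl2, 0 °C) is stereospecific and should give the racemic cis-epoxide F5. Opening of F5 with enantiopure 12 under the conditions of step 8 should give 13 together with its chain diastereomer F6, to be separated by chromatography, and the route is rejoined at 13.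

Further compounds
F1 | step 11 | 4β-benzylthio analogue of 17 (middle unit 2,3-cis-3,4-trans, 3-OBn, 4-SBn) | c1ccccc1COc1ccc([C@@H]2C[C@@H](c3c(OCc4ccccc4)cc(OCc4ccccc4)c4c3O[C@H](c3ccc(OCc5ccccc5)cc3)[C@H](OCc3ccccc3)[C@H]4SCc3ccccc3)c3ccc(OCc4ccccc4)cc3O2)cc1
F2 | step 8 | (2S,3R)-3-[3,5-bis(benzyloxy)phenoxy]-3-[4-(benzyloxy)phenyl]-1,1-diethoxypropan-2-ol | c1ccccc1COc1cc(OCc2ccccc2)cc(c1)O[C@H](c1ccc(OCc2ccccc2)cc1)[C@H](O)C(OCC)OCC
F3 | step 8 | (2S,3R)-2-(benzyloxy)-3-[3,5-bis(benzyloxy)phenoxy]-3-[4-(benzyloxy)phenyl]-1,1-diethoxypropane | c1ccccc1COc1cc(OCc2ccccc2)cc(c1)O[C@H](c1ccc(OCc2ccccc2)cc1)[C@H](OCc1ccccc1)C(OCC)OCC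
F4 | step 8 | 3,5,7,4′-tetra-O-benzylepiafzelechin-(4β→8)-5,7,4′-tri-O-benzylepiafzelechin | c1c(OCc3ccccc3)cc(OCc3ccccc3)c2c1O[C@H](c1ccc(OCc3ccccc3)cc1)[C@H](OCc1ccccc1)[C@H]2c1c(OCc3ccccc3)cc(OCc3ccccc3)c3c1O[C@H](c1ccc(OCc4ccccc4)cc1)[C@H](O)C3
F5 | step 3 | racemic cis-2-[4-(benzyloxy)phenyl]-3-(diethoxymethyl)oxirane | CCOC(OCC)[C@H]1O[C@H]1c1ccc(OCc2ccccc2)cc1.CCOC(OCC)[C@@H]1O[C@@H]1c1ccc(OCc2ccccc2)cc1
F6 | step 3 | (2R,3S)-chain diastereomer of 13, with the same (2S,4R)-flavanyl group | c1ccccc1COc1ccc([C@@H]2C[C@@H](c3c(OCc4ccccc4)cc(OCc4ccccc4)cc3O[C@@H](c3ccc(OCc4ccccc4)cc3)[C@@H](O)C(OCC)OCC)c3ccc(OCc4ccccc4)cc3O2)cc1
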